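**Retrosynthetic overview**
- Target 11 ⇐ O-acetylation of allylic alcohol 10 ⇐ allylic hydroxylation of the C-17 methyl of ent-labd-7-enoate 9.
- 9 ⇐ open-chain all-E trienoate 8 by one catalytic asymmetric proton-initiated cascade. Ring A closes first (C4–C5) and ring B directly after (C9–C10) in the same event, which sets C-5, C-9, C-10 and the 7-ene.
- 8 ⇐ enoate 7 by CuH asymmetric conjugate reduction (sets C-13) ⇐ ketone 5 + phosphonate 6 (HWE) ⇐ farnesyl bromide 1 + methyl acetoacetate 2.
- No protecting groups; every carbon except the acetyl comes from 1, 2 and 6.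

Assumption: (2E,6E)-farnesyl bromide is bought as a catalog reagent, and the target is the ent-labdane antipode encoded in the SMILES (5R,9S,10R,13R, labdane numbering).

**Step 1**
Reactants: 1 (2E,6E)-farnesyl bromide; 2 methyl acetoacetate
Product: 5 (5E,9E)-farnesylacetone, via alkylated keto ester 3 (not isolated), via keto acid 4 (not isolated)
Conditions: NaH, THF, 0 °C to rt; then 2 M NaOH, MeOH, 60 °C; then 2 M HCl to pH 3, 50 °C
Reagents that add atoms: none
Why: Acetoacetic ester synthesis: the soft sodium enolate of 2 displaces the primary allylic bromide by SN2 with the 2E geometry retained, and saponification then acidification frees the β-keto acid, which loses CO2 on warming; no stereocenter is involved.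

**Step 2**
Reactants: 5 (5E,9E)-farnesylacetone; 6 trimethyl phosphonoacetate
Product: 7 methyl (2E,6E,10E)-geranylgeranoate
Conditions: NaH, THF, 0 °C to 50 °C; 2E isomer isolated on silica (E:Z about 4:1)
Reagents that add atoms: none
Why: Horner–Wadsworth–Emmons olefination of a methyl ketone gives mainly the 2E enoate (ester trans to the long chain), and the geometric isomers of such β-methyl enoates separate by chromatography; geometric purity matters because it fixes the face offered in step 3.

**Step 3**
Reactants: 7 methyl (2E,6E,10E)-geranylgeranoate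
Product: 8 methyl (3R,6E,10E)-3,7,11,15-tetramethylhexadeca-6,10,14-trienoate
Conditions: Cu(OAc)2 (3 mol%), (S)-DTBM-SEGPHOS (3.3 mol%), (EtO)2MeSiH (1.5 equiv), t-BuOH (1.5 equiv), toluene, 0 °C
Reagents that add atoms: none
Why: CuH-catalysed asymmetric conjugate reduction touches only the conjugated C2=C3 bond and leaves the three isolated trisubstituted alkenes alone; hydride delivery to the Si face of C-3 of the pure 2E enoate gives 3R (the future C-13), and the ligand antipode is taken instead should the first run show the opposite sense.

**Step 4**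
Reactants: 8 methyl (3R,6E,10E)-3,7,11,15-tetramethylhexadeca-6,10,14-trienoate
Product: 9 methyl ent-labd-7-en-15-oate (5R,9R,10R,13R)
Conditions: confined chiral IDPi Brønsted acid (BINOL-derived imidodiphosphorimidate, bulky 3,3′-aryl groups, N-sulfonyl core; 5 mol%; the antipode that leads to the 5R,10R series), (CF3)3COH, 0 °C, 3 d
Reagents that add atoms: none
Why: Proposed new method: the strongly acidic, confined IDPi protonates the least hindered terminal Me2C=CH alkene enantiofacially, and the all-E triene, folded chair–chair in the catalyst pocket, closes ring A (C4–C5) and ring B (C9–C10) in one anti-periplanar Stork–Eschenmoser cascade, so the 6E and 10E geometries translate into the trans ring fusion with H-5 and H-9 anti to the C-10 methyl while the catalyst's face choice fixes the absolute 5R,9R,10R sense, and the tertiary C-8 cation is quenched by loss of the axial H-7 to the counteranion to give the trisubstituted 7-ene; the closest known reactions are the IDPi-catalysed asymmetric proton-initiated polycyclisation of an all-E homofarnesyl alcohol in fluorinated alcohol and the superacid bicyclisation of farnesyl esters to drim-7-enes, the extension here being an elimination-terminated aliphatic ester whose fixed C-13 centre makes the minor facial isomer a separable diastereomer.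

**Step 5**
Reactants: 9 methyl ent-labd-7-en-15-oate
Product: 10 methyl 17-hydroxy-ent-labd-7-en-15-oate (5R,9S,10R,13R)
Conditions: SeO2 (0.5 equiv), t-BuOOH (3 equiv), CH2Cl2, 0 °C to rt
Reagents that add atoms: selenium dioxide, O=[Se]=O (transfers the oxygen and is re-formed by tert-butyl hydroperoxide, CC(C)(C)OO)
Why: Sharpless-modified Riley allylic oxidation: ene reaction at the less substituted C-7 followed by a [2,3]-sigmatropic shift restores the 7,8-alkene and oxygenates an allylic carbon on the more substituted terminus, where the C-17 methyl is preferred over the hindered C-9 methine as in the drim-7-ene series; no stereocenter is created and the only alkene left is the reacting one.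

**Step 6**
Reactants: 10 methyl 17-hydroxy-ent-labd-7-en-15-oate
Product: 11 methyl (13R)-17-acetoxy-ent-labd-7-en-15-oate (target, CNP0149025.1)
Conditions: Ac2O, pyridine, DMAP (cat.), CH2Cl2, 0 °C to rt
Reagents that add atoms: acetic anhydride, CC(=O)OC(C)=O
Why: DMAP-catalysed acylation of the unhindered primary allylic alcohol; the methyl ester and all four stereocenters are untouched.

**Compound list**
1 | (2E,6E)-farnesyl bromide [(2E,6E)-1-bromo-3,7,11-trimethyldodeca-2,6,10-triene] | CC(C)=CCC/C(C)=C/CC/C(C)=C/CBr | starting material
2 | methyl acetoacetate | COC(=O)CC(C)=O | starting material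
3 | methyl (4E,8E)-2-acetyl-5,9,13-trimethyltetradeca-4,8,12-trienoate (racemic at C-2) | CC(C)=CCC/C(C)=C/CC/C(C)=C/CC(C(C)=O)C(=O)OC | intermediate
4 | (4E,8E)-2-acetyl-5,9,13-trimethyltetradeca-4,8,12-trienoic acid (racemic at C-2) | CC(C)=CCC/C(C)=C/CC/C(C)=C/CC(C(C)=O)C(=O)O | intermediate
5 | (5E,9E)-farnesylacetone [(5E,9E)-6,10,14-trimethylpentadeca-5,9,13-trien-2-one] | CC(C)=CCC/C(C)=C/CC/C(C)=C/CCC(C)=O | intermediate
6 | trimethyl phosphonoacetate | COC(=O)CP(=O)(OC)OC | starting material
7 | methyl (2E,6E,10E)-3,7,11,15-tetramethylhexadeca-2,6,10,14-tetraenoate | CC(C)=CCC/C(C)=C/CC/C(C)=C/CC/C(C)=C/C(=O)OC | intermediate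
8 | methyl (3R,6E,10E)-3,7,11,15-tetramethylhexadeca-6,10,14-trienoate | CC(C)=CCC/C(C)=C/CC/C(C)=C/CC[C@@H](C)CC(=O)OC | intermediate
9 | methyl ent-labd-7-en-15-oate; methyl (3R)-3-methyl-5-[(1R,4aR,8aR)-2,5,5,8a-tetramethyl-1,4,4a,5,6,7,8,8a-octahydronaphthalen-1-yl]pentanoate | COC(=O)C[C@H](C)CC[C@@H]1C(C)=CC[C@@H]2C(C)(C)CCC[C@@]12C | intermediate
10 | methyl 17-hydroxy-ent-labd-7-en-15-oate; methyl (3R)-5-[(1S,4aR,8aR)-2-(hydroxymethyl)-5,5,8a-trimethyl-1,4,4a,5,6,7,8,8a-octahydronaphthalen-1-yl]-3-methylpentanoate | COC(=O)C[C@H](C)CC[C@@H]1C(CO)=CC[C@@H]2C(C)(C)CCC[C@@]12C | intermediate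
11 | methyl (13R)-17-acetoxy-ent-labd-7-en-15-oate; methyl (3R)-5-[(1S,4aR,8aR)-2-(acetoxymethyl)-5,5,8a-trimethyl-1,4,4a,5,6,7,8,8a-octahydronaphthalen-1-yl]-3-methylpentanoate | COC(=O)C[C@H](C)CC[C@@H]1C(COC(C)=O)=CC[C@@H]2C(C)(C)CCC[C@@]12C | target

**Totals**
Total step count: 6. Longest linear sequence: 6 (1 → 5 → 7 → 8 → 9 → 10 → 11).

**Three steps most likely to fail**

Step 4 (bicyclisation). The triene carries no aryl or hydroxyl terminator, so enantiofacial control, complete closure of ring B and regioselective loss of H-7 are all extrapolated; double-bond regioisomers and re-protonation of the product are the expected side paths. Fallback: setting out from 8, an enantioselective bromonium-initiated bicyclisation (1,3-dibromo-5,5-dimethylhydantoin with a chiral BINOL-derived thiophosphoramide Lewis-base catalyst, toluene, −78 °C) would still close both rings at once, but with a softer electrophile held more tightly by the catalyst. It would give the equatorial bromide methyl (3R,5S,9R,10S,13R)-3-bromo-ent-labd-7-en-15-oate F1. Radical debromination (Bu3SnH, AIBN, benzene, 80 °C) then comes back to the route at 9.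

Step 5 (allylic hydroxylation). Over-oxidation to the enal and incomplete conversion are likely. Fallback: setting out from 9, stoichiometric SeO2 in dioxane at 80 °C drives the oxidation through to the enal methyl 17-oxo-ent-labd-7-en-15-oate F2, the usual outcome in the drim-7-ene series. Luche reduction (NaBH4, CeCl3·7H2O, MeOH, 0 °C) then comes back to the route at 10 without touching the saturated methyl ester.

Step 2 (olefination). The E:Z ratio is only about 4:1, separating the isomers on scale is tedious, and any 2Z ester carried forward erodes C-13 in step 3. Fallback: setting out from 1 and 2, the dianion of 2 (NaH then n-BuLi, THF, 0 °C) is alkylated at its terminal carbon by 1 to give the β-keto ester methyl (6E,10E)-7,11,15-trimethyl-3-oxohexadeca-6,10,14-trienoate F3. Its sodium enolate (NaH, Et2O, 0 °C) is trapped with ClP(O)(OEt)2 as the Z enol phosphate methyl (2Z,6E,10E)-3-[(diethoxyphosphoryl)oxy]-7,11,15-trimethylhexadeca-2,6,10,14-tetraenoate F4. Me2CuLi (Et2O, −78 °C) replaces the phosphate by methyl with retention and comes back to the route at geometrically pure 7.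

**Further compounds**
F1 | step 4 | methyl (3R,5S,9R,10S,13R)-3-bromo-ent-labd-7-en-15-oate | COC(=O)C[C@H](C)CC[C@@H]1C(C)=CC[C@@H]2C(C)(C)[C@H](Br)CC[C@@]12C
F2 | step 5 | methyl (5R,9S,10R,13R)-17-oxo-ent-labd-7-en-15-oate | COC(=O)C[C@H](C)CC[C@@H]1C(C=O)=CC[C@@H]2C(C)(C)CCC[C@@]12C
F3 | step 2 | methyl (6E,10E)-7,11,15-trimethyl-3-oxohexadeca-6,10,14-trienoate | CC(C)=CCC/C(C)=C/CC/C(C)=C/CCC(=O)CC(=O)OC
F4 | step 2 | methyl (2Z,6E,10E)-3-[(diethoxyphosphoryl)oxy]-7,11,15-trimethylhexadeca-2,6,10,14-tetraenoate | CC(C)=CCC/C(C)=C/CC/C(C)=C/CC/C(OP(=O)(OCC)OCC)=C/C(=O)OC
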